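**Remarks on the chemistry (assumptions).** Ring atoms are numbered as in the quinate skeleton: C1 carries OH and the carboxyl carbon C7, C2 and C6 are CH2, and C3, C4, C5 are the acylated carbinols. The C2–C3 arm is brought in as a prenyl group and the C4 aldehyde as a (Z)-propenyl group; only the carbons lost on ozonolysis differ from an allyl/vinyl version. 3,4,5-Tris(benzyloxy)benzoic acid 17 and tributyl(prop-1-yn-1-yl)stannane 7 are taken as purchasable.

## Analysis of the target

The target 23 is 3,4,5-tri-O-galloyl-(−)-quinic acid: one cyclohexane ring in which C1 is a tertiary carbinol bearing the carboxyl C7, C2 and C6 are methylenes, and C3, C4, C5 are contiguous secondary carbinols, each esterified with a 3,4,5-trihydroxybenzoyl group. There are four stereocentres. O3 and O4 are cis, O5 is trans to O4, the carboxyl lies on the face of O5 and the free 1-OH on the face of O3 and O4. C1 is a stereocentre only because the two ring arms differ, so its absolute configuration has to be secured independently of the triol. The sensitive groups are the nine phenolic hydroxyls (air and base), the three vicinal aryl esters (acyl migration and cleavage under base) and the free α-hydroxy acid. The cis relation of C7 and O5 makes lactonisation a constant threat whenever O5 is free and C7 is activated. The difficulty lies in building a carbocycle with a quaternary carbinol and three adjacent carbinols in the correct relative and absolute sense, then acylating O3, O4 and O5 but not O1, and finishing under neutral conditions. The strategy rests on the C3–C4 bond of the cyclohexane: it joins two cis carbinol carbons, it is flanked by the oxygenated C5 on one side and the methylene C2 on the other, and both of its carbons can therefore come from aldehydes of an open chain in which C1 and C5 are already fixed.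

## Retrosynthetic reasoning

Target 23 is traced back to the fully benzylated compound 22 by cutting the ten O–CH2Ph bonds (nine aryl ethers, one ester). All phenols and the acid stay masked until a last, neutral hydrogenolysis, which spares the aryl esters.

The three ester C–O bonds of 22 are cut one at a time, each cut releasing acid chloride 18. The first cut, at O5, gives diester 21, which comes from silyl ether 20 by Si–O cleavage. O5 is esterified last because it is the hydroxyl cis to C7: as long as it carries silicon it cannot lactonise while the other two positions are acylated.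

Diester 20 is cut at the O3 ester bond to monoester 19, and 19 at the O4 ester bond to diol 16. In the forward direction the equatorial O4 of the cis-3,4-diol is acylated first, under conditions that stop after one acyl transfer. The more hindered axial O3 follows in a separate step that can be driven to completion. The three acyl groups are identical, so a regioisomeric monoester would lead to the same diester 20. Only the tertiary O1 must stay free throughout, and its low reactivity is relied on.

Acid chloride 18 is traced to acid 17 by cutting the C–Cl bond. It is made once and serves in all three ester-forming steps.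

Diol 16 comes from the spiro-dioxolanone 15 by opening the acyl–oxygen bond of the acyl acetal, so that C7 leaves as its benzyl ester. The acetal is opened before any aryl ester is present, because the opening needs an alkoxide, and while O5 still carries silicon, so that O5 cannot attack C7.

Diol 15 is cut at C3–C4 to the 1,6-dialdehyde 14. This is the only ring bond whose two carbons both carry oxygen at the carbinol level and sit next to a preset oxygenated centre. Cutting it lets both carbons start as aldehydes of equal oxidation state, removes the ring and two stereocentres in one operation, and leaves no redox adjustment afterwards. The forward reaction, a reductive ketyl coupling with a divalent samarium reagent, has to give the cis-diol and place it anti to O5.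

Dialdehyde 14 is traced through bis-ozonide 13 to diene 12 by regarding each aldehyde as one half of a C=C bond. Both alkenes are cleaved together immediately before the coupling, so the fragile dialdehyde is never stored, and the co-products are volatile.

Diene 12 goes back through alkyne 11 (semihydrogenation) and alcohol 10 (silylation) to ynone 9. The C5–H bond is the one disconnected. A ketone at C5 flanked by an alkyne is chosen because reagent-controlled transfer hydrogenation of such ketones sets the carbinol reliably, independent of the remote C1 centre, and under neutral conditions.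

Ynone 9 is cut at C4–C5 (acyl–alkynyl bond) to acid 6 and stannane 7, joined through acid chloride 8. The carboxyl of the malic acid arm thus becomes C5 directly, with no change of chain length.

Acid 6 is cut at C1–C2 to the dioxolanone acid 3 and prenyl bromide 4. The forward alkylation goes through enolate 5 and must replace the C1–H bond with retention; this is what the tert-butyl acetal centre is there for.

Dioxolanone 3 is the acetal of (S)-malic acid 1 with pivalaldehyde 2; the whole absolute configuration of C1 originates in 1.

## Alternatives that were turned down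

Alternative 1: The ring is cut at C5–C6 of a cyclohexanone in which C1 is still a ketone. In the forward sense mercury bis(trifluoroacetate) A3, a divalent mercury salt of formula Hg(OCOCF3)2, hydrates the exocyclic enol ether of the glycoside A2, the hemiacetal opens to a keto-aldehyde, and the mercury enolate closes onto the former anomeric carbon to give the β-hydroxy ketone A1 (Ferrier carbocyclisation). In its favour, C3 and C4 come straight from the chiral pool with no selectivity question, the ring closure is a well-tried reaction, and A1 has O5 free and O3/O4 protected. Against it, A1 has no C1 stereocentre. The one-carbon carboxyl unit must still be added to the ketone, and the face of that addition on a flexible β-oxygenated cyclohexanone decides the quaternary centre, so the hardest centre is left to the end. A1 also loses water easily to the enone. A2 needs a 2,3-cis diol of the D-erythro type with C4 deoxygenated, a pattern that corresponds to allose or gulose and not to glucose, galactose or D-mannose, so inversion and deoxygenation steps precede the key step; a mercury reagent is also required. Compared with the chosen plan, this route is stronger on C3 and C4 and on differentiating O5, which the symmetric triester does not need. The chosen plan fixes C1 first and with certainty, and should not be longer once the sugar has been adjusted.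

Alternative 2: Two ring bonds, C1–C6 and C2–C3, are cut in a [4+2] sense. The dienophile 2-(benzoyloxy)acrolein A5 and the diene buta-1,3-diene A6 combine under a chiral cationic oxazaborolidine Lewis acid to give the cyclohexene A4, with C1 set and the alkene at C4–C5. In its favour, ring and quaternary centre arise in one catalytic step from trivial components. The known follow-up (oxidation of the aldehyde, halolactonisation onto C5, elimination to the C3–C4 alkene, cis-dihydroxylation anti to the lactone bridge) delivers the 3,4-cis/4,5-trans triol in few steps. On step count this alternative is clearly stronger than the chosen route. Against it, every absolute configuration depends on the enantioselectivity of one cycloaddition that pairs the least biased and least reactive diene with an acyloxyacrolein. A4 has a single stereocentre, so its purity cannot be raised by separating diastereomers, and C1 is stereogenic in A4 only through the position of the alkene. A gaseous diene and a moisture-sensitive, superacid-activated catalyst add practical weight. The chosen plan gives up step economy here; in return C1 comes from (S)-malic acid through a crystalline diastereomer, C5 from a catalyst-controlled ketone reduction of a dependable kind, and C3 and C4 from a single ring closure.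

Alternative 3: The ring is cut at C4–C5. A chiral secondary amine of the proline type turns the C3 ketone of keto-aldehyde A8 into the enamine toward C4, which adds to the C5 aldehyde (6-enolexo aldol) to give A7, a protected 3-dehydroquinate with O4 and O5 anti. In its favour, it uses the same malic-derived C1 block, is metal-free and catalytic, sets C4 and C5 together, and distinguishes O4 (benzyl) from O5 (free). Against it, the other α-carbon of the ketone, C2, is next to C1, which carries the acetal oxygen. Enamine or enol formation toward C2 expels that oxygen and opens the dioxolanone, and the product A7, a ketone with oxygen at both β-positions (O1 and O5), is prone to the same loss to give the conjugated enone. C3 must then still be reduced so that O3 ends cis to O4, a third stereochemical question, and the benzyloxy-ketone arm costs extra steps. Compared with the chosen plan it is equal in starting block and stronger in being organocatalytic. The chosen route avoids any β-oxygenated ketone in the ring and creates C3 and C4 at their final oxidation level in one step.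

Key step: step 8

## Route

Step 1
Reactants: 1 (S)-malic acid; 2 pivalaldehyde
Product: 3 2-[(2S,4S)-2-tert-butyl-5-oxo-1,3-dioxolan-4-yl]acetic acid (tert-butyl cis to the CH2CO2H arm)
Conditions: 2 (1.5 equiv), TsOH·H2O (cat.), H2SO4 (cat.), pentane, reflux, Dean–Stark; recrystallisation
Reagents that add atoms: none
Why: Acid-catalysed acetalisation of the α-hydroxy acid unit (Seebach dioxolanone formation); the five-membered acyl acetal is preferred over the six-membered one through the β-carboxyl, and under equilibration the malic acid centre places the tert-butyl group cis, the isomer that should be purified by crystallisation.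

Step 2
Reactants: 3 2-[(2S,4S)-2-tert-butyl-5-oxo-1,3-dioxolan-4-yl]acetic acid; 4 prenyl bromide (1-bromo-3-methylbut-2-ene)
Product: 6 2-[(2S,4S)-2-tert-butyl-4-(3-methylbut-2-en-1-yl)-5-oxo-1,3-dioxolan-4-yl]acetic acid, via dilithium enolate–carboxylate 5 (not isolated)
Conditions: LiN(SiMe3)2 (2.2 equiv), THF, −78 °C; 4 (1.5 equiv), −78 → −30 °C; 1 M HCl work-up
Reagents that add atoms: none
Why: Seebach alkylation with self-regeneration of the stereocentre: the ring C–H is removed to give a planar enolate, the tert-butyl group on the acetal carbon shields one face, and the allylic bromide enters from the other, so C–C replaces C–H with retention and the acid arm stays cis to tert-butyl. The silylamide base is used so that the ring position, and not the CH2 beside the carboxylate, is deprotonated.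

Step 3
Reactants: 6 2-[(2S,4S)-2-tert-butyl-4-(3-methylbut-2-en-1-yl)-5-oxo-1,3-dioxolan-4-yl]acetic acid; 7 tributyl(prop-1-yn-1-yl)stannane
Product: 9 (2S,5S)-2-tert-butyl-5-(3-methylbut-2-en-1-yl)-5-(2-oxopent-3-yn-1-yl)-1,3-dioxolan-4-one, via acid chloride 8 (not isolated)
Conditions: 1-chloro-N,N,2-trimethylprop-1-en-1-amine (1.2 equiv), CH2Cl2, 0 °C → rt; then 7 (1.2 equiv), PdCl2(PPh3)2 (3 mol %), toluene, 50 °C
Reagents that add atoms: none
Why: The chloroenamine makes the acid chloride without free HCl, which protects the trisubstituted alkene and the acetal; Stille acylation then follows (oxidative addition of the acyl chloride to zerovalent palladium formed in situ, transfer of the alkynyl group from tin, reductive elimination). No amine base is present, so the β-oxygenated ketone is not exposed to elimination conditions.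

Step 4
Reactants: 9 (2S,5S)-2-tert-butyl-5-(3-methylbut-2-en-1-yl)-5-(2-oxopent-3-yn-1-yl)-1,3-dioxolan-4-one
Product: 10 (2S,5S)-2-tert-butyl-5-[(2R)-2-hydroxypent-3-yn-1-yl]-5-(3-methylbut-2-en-1-yl)-1,3-dioxolan-4-one
Conditions: Ru[(R,R)-TsNCHPhCHPhNH](η6-p-cymene) (1 mol %), i-PrOH, rt
Reagents that add atoms: none
Why: Noyori asymmetric transfer hydrogenation of an α,β-acetylenic ketone; the alkynyl group takes the place that aryl takes in aryl ketone reductions, so the (R,R) ligand should deliver hydride to give the (R)-carbinol (C5) under catalyst control, whatever the bias of the remote C1 centre. The neutral medium generates no alkoxide that could attack the dioxolanone carbonyl, and C≡C and C=C are left alone.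

Step 5
Reactants: 10 (2S,5S)-2-tert-butyl-5-[(2R)-2-hydroxypent-3-yn-1-yl]-5-(3-methylbut-2-en-1-yl)-1,3-dioxolan-4-one
Product: 11 (2S,5S)-2-tert-butyl-5-[(2R)-2-(tert-butyldimethylsilyloxy)pent-3-yn-1-yl]-5-(3-methylbut-2-en-1-yl)-1,3-dioxolan-4-one
Conditions: TBSOTf (1.3 equiv), 2,6-lutidine (2 equiv), CH2Cl2, −78 → 0 °C
Reagents that add atoms: tert-butyldimethylsilyl triflate, CC(C)(C)[Si](C)(C)OS(=O)(=O)C(F)(F)F
Why: Silylation of a secondary alcohol with a silyl triflate and a hindered pyridine base; it is fast at low temperature and caps O5 before it can translactonise onto C7.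

Step 6
Reactants: 11 (2S,5S)-2-tert-butyl-5-[(2R)-2-(tert-butyldimethylsilyloxy)pent-3-yn-1-yl]-5-(3-methylbut-2-en-1-yl)-1,3-dioxolan-4-one
Product: 12 (2S,5S)-2-tert-butyl-5-[(2R,3Z)-2-(tert-butyldimethylsilyloxy)pent-3-en-1-yl]-5-(3-methylbut-2-en-1-yl)-1,3-dioxolan-4-one
Conditions: H2 (1 atm), Pd/CaCO3 poisoned with Pb(OAc)2 (Lindlar catalyst), quinoline, EtOAc, rt
Reagents that add atoms: none
Why: Lindlar semihydrogenation (syn addition) turns the alkyne into an alkene that ozone can cleave to an aldehyde; the trisubstituted prenyl alkene is not reduced on the poisoned catalyst, and the alkene geometry is immaterial because the bond is cleaved next.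

Step 7
Reactants: 12 (2S,5S)-2-tert-butyl-5-[(2R,3Z)-2-(tert-butyldimethylsilyloxy)pent-3-en-1-yl]-5-(3-methylbut-2-en-1-yl)-1,3-dioxolan-4-one
Product: 14 (2R)-2-(tert-butyldimethylsilyloxy)-3-[(2S,4R)-2-tert-butyl-5-oxo-4-(2-oxoethyl)-1,3-dioxolan-4-yl]propanal, via bis-ozonide 13 (not isolated)
Conditions: O3, CH2Cl2, −78 °C (Sudan Red 7B as end-point indicator); then PPh3 (2.5 equiv), −78 °C → rt; used at once
Reagents that add atoms: ozone, [O-][O+]=O
Why: Ozonolysis (Criegee mechanism) of both alkenes with reductive work-up gives the two aldehydes, C3 from the prenyl group and C4 from the propenyl group; the co-products are volatile. The neutral phosphine reduction avoids epimerisation of the α-silyloxy aldehyde at C5 and β-elimination of the C1 oxygen, and the indicator limits excess ozone at the acetal C–H.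

Step 8
Reactants: 14 (2R)-2-(tert-butyldimethylsilyloxy)-3-[(2S,4R)-2-tert-butyl-5-oxo-4-(2-oxoethyl)-1,3-dioxolan-4-yl]propanal
Product: 15 (2S,5S,7R,8R,9R)-2-tert-butyl-7-(tert-butyldimethylsilyloxy)-8,9-dihydroxy-1,3-dioxaspiro[4.5]decan-4-one (5-O-TBS quinate skeleton with O1 and C7 held in the pivalaldehyde acetal; O3/O4 cis, O4/O5 trans)
Conditions: SmI2 (3 equiv, 0.1 M in THF), t-BuOH (3 equiv), THF (0.01 M in 14), −78 °C → rt; aq. NaHCO3/Na2S2O3 work-up
Reagents that add atoms: none
Why: SmI2 (divalent samarium) transfers one electron to each aldehyde, and the two ketyls, held together through oxophilic trivalent samarium, join at carbon to form C3–C4. The closest known reaction type is the SmI2 pinacol cyclisation of 1,6-dialdehydes to cis-cyclohexane-1,2-diols, as used for carbasugars and inositols. The cyclohexane closes in a 6-exo sense (counted as attack of one ketyl carbon on the other carbonyl carbon) through a chair-like array. C3 and C4 are set relative to each other by the samarium bridge, which keeps both oxygens on one side and gives the cis-diol. C4 is set relative to C5 by the silyloxy group, which takes the position anti to the metal-bound C4 oxygen for steric and dipole reasons, so O4 ends trans to O5 and the ring forms in the chair with O4 and O5 equatorial. The step needs one diol (3,4-cis, 4,5-trans) out of four; the fixed C5 (R) centre and the chelation supply this, with C1 already in place. t-BuOH protonates the samarium alkoxides and high dilution suppresses intermolecular coupling. The silyl ether is a poor leaving group next to the ketyl, and neither new alkoxide can reach the dioxolanone carbonyl because both are trans to C7.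

Step 9
Reactants: 15 (2S,5S,7R,8R,9R)-2-tert-butyl-7-(tert-butyldimethylsilyloxy)-8,9-dihydroxy-1,3-dioxaspiro[4.5]decan-4-one
Product: 16 benzyl 5-O-(tert-butyldimethylsilyl)-(−)-quinate (benzyl ester at C7; free 1-, 3- and 4-OH)
Conditions: BnOH (10 equiv), BnONa (0.3 equiv), THF, 0 °C → rt; aq. NH4Cl work-up
Reagents that add atoms: benzyl alcohol, OCc1ccccc1
Why: Alkoxide-catalysed alcoholysis of the Seebach dioxolanone: benzyloxide adds to the acyl carbon, the hemiacetal alkoxide collapses to pivalaldehyde and the C1 alkoxide, which regenerates benzyloxide. O5 is still silylated and cannot lactonise onto C7, and the short exposure to a catalytic amount of alkoxide at low temperature should leave the silyl group on O5.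

Step 10
Reactants: 17 3,4,5-tris(benzyloxy)benzoic acid
Product: 18 3,4,5-tris(benzyloxy)benzoyl chloride
Conditions: (COCl)2 (1.5 equiv), DMF (cat.), CH2Cl2, 0 °C → rt; evaporation, recrystallisation from toluene/hexane
Reagents that add atoms: oxalyl chloride, ClC(=O)C(=O)Cl
Why: Acid chloride formation through the Vilsmeier-type chloroiminium ion; the benzyl aryl ethers tolerate it, the gaseous co-products leave, and the crystalline chloride can be kept for the three ester-forming steps.

Step 11
Reactants: 16 benzyl 5-O-(tert-butyldimethylsilyl)-(−)-quinate; 18 3,4,5-tris(benzyloxy)benzoyl chloride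
Product: 19 benzyl 5-O-(tert-butyldimethylsilyl)-4-O-[3,4,5-tris(benzyloxy)benzoyl]-(−)-quinate (free 1- and 3-OH)
Conditions: 18 (1.05 equiv), Me2SnCl2 (5 mol %), i-Pr2NEt (1.5 equiv), THF, 0 °C → rt
Reagents that add atoms: none
Why: Dimethyltin dichloride-catalysed monoacylation of a 1,2-diol: tin binds the cis-3,4-diol as a chelate and raises the nucleophilicity of one oxygen, by analogy with pyranoside cis-diols the equatorial O4, while the isolated tertiary O1 is not activated. The reaction should stop after one acyl transfer because the monoester no longer chelates tin. Any O3 monoester that forms would give the same diester in step 12.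

Step 12
Reactants: 19 benzyl 5-O-(tert-butyldimethylsilyl)-4-O-[3,4,5-tris(benzyloxy)benzoyl]-(−)-quinate; 18 3,4,5-tris(benzyloxy)benzoyl chloride
Product: 20 benzyl 5-O-(tert-butyldimethylsilyl)-3,4-bis-O-[3,4,5-tris(benzyloxy)benzoyl]-(−)-quinate (free 1-OH)
Conditions: 18 (1.5 equiv), pyridine (4 equiv), DMAP (0.2 equiv), CH2Cl2, 0 °C → rt
Reagents that add atoms: none
Why: DMAP-catalysed acylation through the N-acylpyridinium ion esterifies the axial secondary O3; the tertiary O1, on a fully substituted carbon next to the ester, should react far more slowly. O5 is still silylated, so no hydroxyl cis to C7 is free while this more hindered position is driven to completion.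

Step 13
Reactants: 20 benzyl 5-O-(tert-butyldimethylsilyl)-3,4-bis-O-[3,4,5-tris(benzyloxy)benzoyl]-(−)-quinate
Product: 21 benzyl 3,4-bis-O-[3,4,5-tris(benzyloxy)benzoyl]-(−)-quinate (free 1- and 5-OH)
Conditions: HF·pyridine, pyridine, THF, 0 °C → rt
Reagents that add atoms: none
Why: Fluoride-driven Si–O cleavage under buffered, non-basic conditions; no alkoxide is formed, so neither acyl migration from O4 to O5 nor attack of O5 on the benzyl ester is promoted.

Step 14
Reactants: 21 benzyl 3,4-bis-O-[3,4,5-tris(benzyloxy)benzoyl]-(−)-quinate; 18 3,4,5-tris(benzyloxy)benzoyl chloride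
Product: 22 benzyl 3,4,5-tris-O-[3,4,5-tris(benzyloxy)benzoyl]-(−)-quinate (free 1-OH)
Conditions: 18 (1.5 equiv), pyridine (4 equiv), DMAP (0.2 equiv), CH2Cl2, 0 °C → rt
Reagents that add atoms: none
Why: DMAP-catalysed acylation of the equatorial secondary O5; intermolecular acyl transfer should outrun lactonisation, which would need the inverted chair with C7, O4 and O5 all axial. A shift of the O4 acyl group to O5 would only free O4 for acylation and lead to the same triester, and O1 stays free for the reason given in step 12.

Step 15
Reactants: 22 benzyl 3,4,5-tris-O-[3,4,5-tris(benzyloxy)benzoyl]-(−)-quinate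
Product: 23 3,4,5-tri-O-galloyl-(−)-quinic acid (CNP0148451.1)
Conditions: H2 (1 atm), Pd/C (10 %), THF/MeOH, rt
Reagents that add atoms: none
Why: Hydrogenolysis cleaves the nine benzyl aryl ethers and the benzyl ester in one operation; aryl esters, the tertiary alcohol and the cyclohexane are inert, and the neutral medium should prevent galloyl migration.

## Compound list

1 | (S)-malic acid | O[C@@H](CC(=O)O)C(=O)O | starting material
2 | pivalaldehyde | CC(C)(C)C=O | starting material
3 | 2-[(2S,4S)-2-tert-butyl-5-oxo-1,3-dioxolan-4-yl]acetic acid | OC(=O)C[C@@H]1O[C@H](C(C)(C)C)OC1=O | intermediate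
4 | prenyl bromide (1-bromo-3-methylbut-2-ene) | CC(C)=CCBr | starting material
5 | dilithium (S)-2-tert-butyl-5-(carboxylatomethyl)-1,3-dioxol-4-olate (enolate–carboxylate of 3) | [Li+].[Li+].[O-]C(=O)CC1=C([O-])O[C@@H](C(C)(C)C)O1 | intermediate
6 | 2-[(2S,4S)-2-tert-butyl-4-(3-methylbut-2-en-1-yl)-5-oxo-1,3-dioxolan-4-yl]acetic acid | OC(=O)C[C@]1(CC=C(C)C)O[C@H](C(C)(C)C)OC1=O | intermediate
7 | tributyl(prop-1-yn-1-yl)stannane | CC#C[Sn](CCCC)(CCCC)CCCC | starting material
8 | 2-[(2S,4S)-2-tert-butyl-4-(3-methylbut-2-en-1-yl)-5-oxo-1,3-dioxolan-4-yl]acetyl chloride | ClC(=O)C[C@]1(CC=C(C)C)O[C@H](C(C)(C)C)OC1=O | intermediate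
9 | (2S,5S)-2-tert-butyl-5-(3-methylbut-2-en-1-yl)-5-(2-oxopent-3-yn-1-yl)-1,3-dioxolan-4-one | CC#CC(=O)C[C@]1(CC=C(C)C)O[C@H](C(C)(C)C)OC1=O | intermediate
10 | (2S,5S)-2-tert-butyl-5-[(2R)-2-hydroxypent-3-yn-1-yl]-5-(3-methylbut-2-en-1-yl)-1,3-dioxolan-4-one | CC#C[C@H](O)C[C@]1(CC=C(C)C)O[C@H](C(C)(C)C)OC1=O | intermediate
11 | (2S,5S)-2-tert-butyl-5-[(2R)-2-(tert-butyldimethylsilyloxy)pent-3-yn-1-yl]-5-(3-methylbut-2-en-1-yl)-1,3-dioxolan-4-one | CC#C[C@H](O[Si](C)(C)C(C)(C)C)C[C@]1(CC=C(C)C)O[C@H](C(C)(C)C)OC1=O | intermediate
12 | (2S,5S)-2-tert-butyl-5-[(2R,3Z)-2-(tert-butyldimethylsilyloxy)pent-3-en-1-yl]-5-(3-methylbut-2-en-1-yl)-1,3-dioxolan-4-one | C/C=C\[C@H](O[Si](C)(C)C(C)(C)C)C[C@]1(CC=C(C)C)O[C@H](C(C)(C)C)OC1=O | intermediate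
13 | bis-ozonide of 12 (two 1,2,4-trioxolanes; mixture of isomers at the ozonide carbons) | CC1OOC(O1)[C@H](O[Si](C)(C)C(C)(C)C)C[C@]2(CC3OOC(C)(C)O3)O[C@H](C(C)(C)C)OC2=O | intermediate
14 | (2R)-2-(tert-butyldimethylsilyloxy)-3-[(2S,4R)-2-tert-butyl-5-oxo-4-(2-oxoethyl)-1,3-dioxolan-4-yl]propanal | O=C[C@H](O[Si](C)(C)C(C)(C)C)C[C@]1(CC=O)O[C@H](C(C)(C)C)OC1=O | intermediate
15 | (2S,5S,7R,8R,9R)-2-tert-butyl-7-(tert-butyldimethylsilyloxy)-8,9-dihydroxy-1,3-dioxaspiro[4.5]decan-4-one | CC(C)(C)[Si](C)(C)O[C@@H]1C[C@@]2(O[C@H](C(C)(C)C)OC2=O)C[C@@H](O)[C@H]1O | intermediate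
16 | benzyl 5-O-(tert-butyldimethylsilyl)-(−)-quinate | CC(C)(C)[Si](C)(C)O[C@@H]1C[C@](O)(C(=O)OCc2ccccc2)C[C@@H](O)[C@H]1O | intermediate
17 | 3,4,5-tris(benzyloxy)benzoic acid | OC(=O)c1cc(OCc2ccccc2)c(OCc2ccccc2)c(OCc2ccccc2)c1 | starting material
18 | 3,4,5-tris(benzyloxy)benzoyl chloride | ClC(=O)c1cc(OCc2ccccc2)c(OCc2ccccc2)c(OCc2ccccc2)c1 | intermediate
19 | benzyl 5-O-(tert-butyldimethylsilyl)-4-O-[3,4,5-tris(benzyloxy)benzoyl]-(−)-quinate | CC(C)(C)[Si](C)(C)O[C@@H]1C[C@](O)(C(=O)OCc2ccccc2)C[C@@H](O)[C@H]1OC(=O)c1cc(OCc2ccccc2)c(OCc2ccccc2)c(OCc2ccccc2)c1 | intermediate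
20 | benzyl 5-O-(tert-butyldimethylsilyl)-3,4-bis-O-[3,4,5-tris(benzyloxy)benzoyl]-(−)-quinate | CC(C)(C)[Si](C)(C)O[C@@H]1C[C@](O)(C(=O)OCc2ccccc2)C[C@@H](OC(=O)c2cc(OCc3ccccc3)c(OCc3ccccc3)c(OCc3ccccc3)c2)[C@H]1OC(=O)c1cc(OCc2ccccc2)c(OCc2ccccc2)c(OCc2ccccc2)c1 | intermediate
21 | benzyl 3,4-bis-O-[3,4,5-tris(benzyloxy)benzoyl]-(−)-quinate | O[C@@H]1C[C@](O)(C(=O)OCc2ccccc2)C[C@@H](OC(=O)c2cc(OCc3ccccc3)c(OCc3ccccc3)c(OCc3ccccc3)c2)[C@H]1OC(=O)c1cc(OCc2ccccc2)c(OCc2ccccc2)c(OCc2ccccc2)c1 | intermediate
22 | benzyl 3,4,5-tris-O-[3,4,5-tris(benzyloxy)benzoyl]-(−)-quinate | O=C(O[C@@H]1C[C@](O)(C(=O)OCc2ccccc2)C[C@@H](OC(=O)c2cc(OCc3ccccc3)c(OCc3ccccc3)c(OCc3ccccc3)c2)[C@H]1OC(=O)c1cc(OCc2ccccc2)c(OCc2ccccc2)c(OCc2ccccc2)c1)c1cc(OCc2ccccc2)c(OCc2ccccc2)c(OCc2ccccc2)c1 | intermediate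
23 | 3,4,5-tri-O-galloyl-(−)-quinic acid (CNP0148451.1) | O=C(O[C@@H]1C[C@](O)(C(=O)O)C[C@@H](OC(=O)c2cc(O)c(O)c(O)c2)[C@H]1OC(=O)c1cc(O)c(O)c(O)c1)c1cc(O)c(O)c(O)c1 | target

## Step count and risks

Total: 15 steps. Longest linear sequence: 14 steps (steps 1–9 and 11–15, from 1 to 23); step 10 prepares acid chloride 18 in a side branch.

**Step 8 (key step).** The most likely failure is insufficient diastereocontrol among the four possible diols. In the favoured chair the ring oxygen of the spiro-dioxolanone sits syn-axial to the forming O3, which may erode the anti-to-O5 preference. A second electron transfer at the C4 ketyl before coupling would expel the silyloxy group, and simple reduction or intermolecular coupling would compete if the dilution is inadequate. Epimerisation of C5 in the dialdehyde before coupling would also pass through unnoticed. Fallback: set out from diene 12 and close the same C3–C4 bond by ring-closing metathesis (second-generation Grubbs catalyst RuCl2(=CHPh)(PCy3)(H2IMes), toluene, 80 °C). This should give (2S,5S,9R)-2-tert-butyl-9-(tert-butyldimethylsilyloxy)-1,3-dioxaspiro[4.5]dec-7-en-4-one F1, the cyclohexene with the C3–C4 double bond. Cis-dihydroxylation (OsO4 cat., N-methylmorpholine N-oxide, acetone/H2O) from the face opposite the allylic silyloxy group should then give the cis-diol trans to O5, and the route is rejoined at 15.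

**Step 2.** Deprotonation may occur at the CH2 next to the carboxylate and not at the ring carbon, followed by β-elimination of the ring oxygen and loss of the dioxolanone; the dianion may also alkylate sluggishly and with lower facial selectivity than a simple enolate. Fallback: set out from 3 and remove the carboxylate before the alkylation. Borane reduction (BH3·SMe2, THF) gives (2S,5S)-2-tert-butyl-5-(2-hydroxyethyl)-1,3-dioxolan-4-one F2. Silylation (TBSCl, imidazole) gives (2S,5S)-2-tert-butyl-5-[2-(tert-butyldimethylsilyloxy)ethyl]-1,3-dioxolan-4-one F3. Alkylation of its monoenolate (LiN(i-Pr)2, THF, −78 °C, then 4) gives (2S,5S)-2-tert-butyl-5-[2-(tert-butyldimethylsilyloxy)ethyl]-5-(3-methylbut-2-en-1-yl)-1,3-dioxolan-4-one F4. Jones oxidation (CrO3, H2SO4, acetone, 0 °C), which removes the primary silyl ether and oxidises to the acid, rejoins the route at 6.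

**Step 9.** Under alkoxide the silyl group may migrate from O5 to O4, which would change the order in which the hydroxyls are esterified later and expose O5 to C7; attack at the hindered acyl carbon may also be slow. Fallback: set out from 15 and saponify the acyl acetal in water (LiOH, THF/H2O, 0 °C), which leaves a carboxylate that cannot be attacked by O5, to give 5-O-(tert-butyldimethylsilyl)-(−)-quinic acid F5. O-alkylation of the carboxylate (BnBr, KHCO3, DMF) rejoins the route at 16.

**Step 11.** Site control may be incomplete: the neighbouring silyl ether or the 1,3-related O1/O3 pair may disturb the tin chelate, so that both monoesters, some diester and unreacted diol arise together. All of them converge on 20, but the material becomes hard to follow and to purify. Fallback: set out from 16 and give up the one-at-a-time esterification. HF·pyridine (pyridine, THF) removes the silyl group to give benzyl (−)-quinate F6. Exhaustive acylation of its three secondary hydroxyls with an excess of 18 (pyridine, DMAP, CH2Cl2) rejoins the route at 22.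

**Step 12.** Acylation of the axial O3, next to the O4 ester and syn-axial to O1, may stall, and forcing it may start to acylate the tertiary O1. Fallback: set out from 15, in which O1 is locked in the acetal throughout all acylations. Acylation of the 3,4-diol with 18 (pyridine, DMAP) gives the 3,4-bis-O-[3,4,5-tris(benzyloxy)benzoyl] 5-O-silyl spiro-dioxolanone F7. HF·pyridine gives its 5-hydroxy compound F8. A third acylation with 18 gives the 3,4,5-tris-O-[3,4,5-tris(benzyloxy)benzoyl] spiro-dioxolanone F9. Acid hydrolysis of the acyl acetal (CF3CO2H/H2O, CH2Cl2) gives 3,4,5-tris-O-[3,4,5-tris(benzyloxy)benzoyl]-(−)-quinic acid F10. Hydrogenolysis (H2, Pd/C) then rejoins the route at 23.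

## Further compounds

F1 | step 8 | (2S,5S,9R)-2-tert-butyl-9-(tert-butyldimethylsilyloxy)-1,3-dioxaspiro[4.5]dec-7-en-4-one | CC(C)(C)[Si](C)(C)O[C@@H]1C[C@@]2(O[C@H](C(C)(C)C)OC2=O)CC=C1
F2 | step 2 | (2S,5S)-2-tert-butyl-5-(2-hydroxyethyl)-1,3-dioxolan-4-one | OCC[C@@H]1O[C@H](C(C)(C)C)OC1=O
F3 | step 2 | (2S,5S)-2-tert-butyl-5-[2-(tert-butyldimethylsilyloxy)ethyl]-1,3-dioxolan-4-one | CC(C)(C)[Si](C)(C)OCC[C@@H]1O[C@H](C(C)(C)C)OC1=O
F4 | step 2 | (2S,5S)-2-tert-butyl-5-[2-(tert-butyldimethylsilyloxy)ethyl]-5-(3-methylbut-2-en-1-yl)-1,3-dioxolan-4-one | CC(C)(C)[Si](C)(C)OCC[C@]1(CC=C(C)C)O[C@H](C(C)(C)C)OC1=O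
F5 | step 9 | 5-O-(tert-butyldimethylsilyl)-(−)-quinic acid | CC(C)(C)[Si](C)(C)O[C@@H]1C[C@](O)(C(=O)O)C[C@@H](O)[C@H]1O
F6 | step 11 | benzyl (−)-quinate | O[C@@H]1C[C@](O)(C(=O)OCc2ccccc2)C[C@@H](O)[C@H]1O
F7 | step 12 | 3,4-bis-O-[3,4,5-tris(benzyloxy)benzoyl] derivative of 15 (5-O-TBS, spiro-dioxolanone) | CC(C)(C)[Si](C)(C)O[C@@H]1C[C@@]2(O[C@H](C(C)(C)C)OC2=O)C[C@@H](OC(=O)c2cc(OCc3ccccc3)c(OCc3ccccc3)c(OCc3ccccc3)c2)[C@H]1OC(=O)c1cc(OCc2ccccc2)c(OCc2ccccc2)c(OCc2ccccc2)c1
F8 | step 12 | 5-hydroxy 3,4-bis-O-[3,4,5-tris(benzyloxy)benzoyl] spiro-dioxolanone | O[C@@H]1C[C@@]2(O[C@H](C(C)(C)C)OC2=O)C[C@@H](OC(=O)c2cc(OCc3ccccc3)c(OCc3ccccc3)c(OCc3ccccc3)c2)[C@H]1OC(=O)c1cc(OCc2ccccc2)c(OCc2ccccc2)c(OCc2ccccc2)c1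
F9 | step 12 | 3,4,5-tris-O-[3,4,5-tris(benzyloxy)benzoyl] spiro-dioxolanone | O=C(O[C@@H]1C[C@@]2(O[C@H](C(C)(C)C)OC2=O)C[C@@H](OC(=O)c2cc(OCc3ccccc3)c(OCc3ccccc3)c(OCc3ccccc3)c2)[C@H]1OC(=O)c1cc(OCc2ccccc2)c(OCc2ccccc2)c(OCc2ccccc2)c1)c1cc(OCc2ccccc2)c(OCc2ccccc2)c(OCc2ccccc2)c1
F10 | step 12 | 3,4,5-tris-O-[3,4,5-tris(benzyloxy)benzoyl]-(−)-quinic acid | O=C(O[C@@H]1C[C@](O)(C(=O)O)C[C@@H](OC(=O)c2cc(OCc3ccccc3)c(OCc3ccccc3)c(OCc3ccccc3)c2)[C@H]1OC(=O)c1cc(OCc2ccccc2)c(OCc2ccccc2)c(OCc2ccccc2)c1)c1cc(OCc2ccccc2)c(OCc2ccccc2)c(OCc2ccccc2)c1
A1 | alternative 1 | 3,4-di-O-benzyl-3,4,5-trihydroxycyclohexanone (quinate configuration at C3, C4, C5) | O[C@@H]1CC(=O)C[C@@H](OCc2ccccc2)[C@H]1OCc3ccccc3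
A2 | alternative 1 | methyl 2,3-di-O-benzyl-4,6-dideoxy-D-erythro-hex-5-enopyranoside (either anomer) | COC1OC(=C)C[C@@H](OCc2ccccc2)[C@H]1OCc1ccccc1
A3 | alternative 1 | mercury bis(trifluoroacetate), Hg(OCOCF3)2 | [Hg+2].[O-]C(=O)C(F)(F)F.[O-]C(=O)C(F)(F)F
A4 | alternative 2 | (S)-1-formylcyclohex-3-en-1-yl benzoate | C1=CC[C@](OC(=O)c2ccccc2)(C=O)CC1
A5 | alternative 2 | 2-(benzoyloxy)acrolein | C=C(OC(=O)c1ccccc1)C=O
A6 | alternative 2 | buta-1,3-diene | C=CC=C
A7 | alternative 3 | 4-O-benzyl-3-dehydroquinate as the C1 spiro-dioxolanone (free 5-OH) | O[C@@H]1C[C@@]2(O[C@H](C(C)(C)C)OC2=O)CC(=O)[C@H]1OCc3ccccc3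
A8 | alternative 3 | 2-tert-butyl-5-[3-(benzyloxy)-2-oxopropyl]-5-(2-oxoethyl)-1,3-dioxolan-4-one (keto-aldehyde, C1 and acetal configured as in 14) | O=CC[C@]1(CC(=O)COCc2ccccc2)O[C@H](C(C)(C)C)OC1=O
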